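(The readings are simulated with made-up constants, and the scatter is random.)

The trap with a closed-flask yield is to carry it unchanged to a fed flask or a flow tank. The midnight run's 69.2% of Q at 12.0 min tells how far G got, not how the rate followed G on the way. Elm repeats the midnight recipe, so that reading is the estimate for elm.

| flask | G | J | E | remark | time |
|---|---|---|---|---|---|
| midnight | 20 mM | 16 mM | 0.78 µM | run made earlier |  |
| noon | 20 mM | 16 mM | 0.39 µM | run made earlier |  |
| summer | 20 mM | 16 mM | 1.6 µM | run made earlier |  |
| dawn | 30 mM | 16 mM | 0.78 µM | run made earlier |  |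
| birch | 20 mM (fed, over 9.60 min) | 16.0 mM | 0.78 µM | a stirred flask in which G is dosed at a steady rate over 9.60 min without added volume, worked up at 12 min | 12 min |
| alder | 20 mM | 16.0 mM (fed, over 9.60 min) | 0.78 µM | all but J at the start; J goes in evenly over 9.60 min, the run ends at 12 min | 12 min |
| ash | 20 mM | 16.0 mM | 0.78 µM | one stirred flow tank at steady state, fed with the mixture as stated, mean residence time 12 min |  |
| elm | 20 mM | 16.0 mM | 0.78 µM | everything together in a closed stirred flask, run for 12 min | 12 min |

| run | time / min | Q / % | G / % |
|---|---|---|---|
| midnight | 1.50 | 11.7 | 89.1 |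
| midnight | 4.00 | 27.2 | 70.7 |
| midnight | 8.00 | 51.7 | 49.4 |
| midnight | 12.0 | 69.2 | 32.4 |
| noon | 2.50 | 8.7 | 91.0 |
| noon | 5.00 | 17.8 | 79.9 |
| noon | 8.00 | 28.0 | 70.3 |
| noon | 10.0 | 37.5 | 64.3 |
| summer | 0.833 | 12.5 | 86.9 |
| summer | 2.00 | 29.2 | 68.7 |
| summer | 4.00 | 51.7 | 46.2 |
| summer | 10.0 | 81.4 | 18.0 |
| dawn | 2.50 | 16.0 | 83.7 |
| dawn | 5.00 | 31.1 | 67.4 |
| dawn | 8.00 | 46.8 | 53.6 |
| dawn | 10.0 | 54.1 | 46.7 |

(each reading ± 1 percentage point)

- the stated concentrations are those of everything mixed, before any reaction; amounts are the same in each set-up
- steps thought possible: G + E <-> D; D -> Z + L; J + Z <-> X; X -> E + Q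
- the feed brings no volume worth counting
- the earlier runs were made in a closed, stirred flask

1. the set-up with the highest amount of Q at the outlet or at the end, in percent of the G put in ("none" if the first two lie within 2 percentage points) (birch / alder / ash / elm / none)
2. amount of Q at the outlet or at the end, in percent of the G put in, birch
3. amount of Q at the outlet or at the end, in percent of the G put in, alder
4. amount of Q at the outlet or at the end, in percent of the G put in, ash
5. amount of Q at the outlet or at the end, in percent of the G put in, elm

Two extreme flasks, both tied to the midnight run, bracket birch and ash. In the zero-order extreme the rate ignores G, so birch and ash copy the midnight figure. In the first-order extreme, with E held at its charge (pseudo-first-order), the midnight G reading gives a clearance constant of 0.0939 min⁻¹, the fraction of the free G that this charge of E removes per minute. It predicts 47.2% of G at 8.00 min in the midnight run, against a reading of 49.4%. With it, ash gives 53.0% of Q and birch, whose G starts from nothing and builds up during dosing, gives 47.4%.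

Birch and ash should lie between these extremes. The mean rates of Q read 1.36 mM min⁻¹ up to 4.00 min in the midnight run and 1.87 mM min⁻¹ up to 5.00 min in the dawn run, which reads as an order in G of about 0.780. Because that order lies nearer one than nought, interpolating by it gives this reckoning's 56.6% for ash and 52.2% for birch. In alder, J arrives at 1.67 mM min⁻¹, close to the 1.56 mM min⁻¹ read as the opening use of J in the midnight run, so alder should trail elm slightly. J is the limiting reagent, and its charge caps Q at 80.0%, above the midnight reading.

The forecast names elm best at 69%, with alder at 65%, ash at 57% and birch at 52%, holding that “the rate depends mainly on G and J matters only when nearly gone”.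

The flask gives 68.9% for elm, 65.1% for alder, 55.6% for ash and 50.2% for birch, so elm is best, and the forecast holds.

    G + E ⇌ D (K = 36.0 L mol⁻¹, k = 39700 L mol⁻¹ s⁻¹)
    D → Z + L (k = 89.9 s⁻¹)
    J + Z ⇌ X (K = 41.0 L mol⁻¹, k = 1.08 × 10⁶ L mol⁻¹ s⁻¹)
    X → E + Q (k = 3720 s⁻¹)

In alder at 5.43 min, D falls back 12 times faster than it goes on, and X falls back 7.1 times faster. Both bindings run near balance in alder at that moment. Ash and birch stand 2.6 percentage points and 2.8 points above their clearance figures. For the neighbour of alder charged with 12 mM of G, which ends with 28% of its G and 46% of its J still unbound, the midnight clearance constant gives 67.6% of Q. That neighbour reaches 72.2%, with E at 89.0% of the catalyst against 77.5% in alder at 12.0 min.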